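**Plan**

- Retrosynthetic cuts: the 5-OH is masked as a triflate and the C2=C3 double bond is taken back to a flavanone. Ring C is then cut at three bonds at once, C8a–O1, C4a–C4 and O1–C2, leaving a ring A aryne (C4a≡C8a) and an alpha-methoxycinnamic acid that carries ring B, C2, C3 and C4.
- Enabling feature: on ring A the neighbouring carbons C4a and C8a hold the acyl carbon C4 and the ring oxygen O1, the two halves of a carboxyl C–O bond, so an aryne between these two carbons can accept both in one event.
- Forward order: ring A is bought as a salicylaldehyde and converted in four steps into an ortho-silyl bis-triflate. Ring B arrives with the acid (one step). Ring C is the only ring made, in the aryne step. Dehydrogenation and triflate cleavage finish the flavone.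
- Stereochemistry: the target has no stereocentre. C2 and C3 of the flavanone arise racemic and trans under thermodynamic control and are erased by the dehydrogenation. The Z alkene of the acid is the thermodynamic isomer.

Key step: step 6

Remark: flavone numbering (O1, C2, C3, C4, C4a, C5 to C8, C8a; ring B primed) is used for rings A and C in the plan and from step 6 on, while steps 1 to 5 use the locants of the compound names. The two aldehydes and methyl methoxyacetate are taken to be commercial, and the aryne regiochemistry rests on the assumption that the C5 triflate outweighs the C8 methoxyl.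

**Route**

Step 1
Reactants: 1 2-hydroxy-4,5-dimethoxybenzaldehyde
Product: 2 3-bromo-2-hydroxy-4,5-dimethoxybenzaldehyde
Conditions: NBS (1.05 equiv), MeCN, 0 °C to rt
Reagents that add atoms: N-bromosuccinimide, O=C1CCC(=O)N1Br
Why: Electrophilic aromatic bromination should go to C3 alone, the position ortho to the free phenol and to the C4 methoxyl and meta to the formyl group, whereas C6 is activated by a single methoxyl and lies ortho to the aldehyde.

Step 2
Reactants: 2 3-bromo-2-hydroxy-4,5-dimethoxybenzaldehyde
Product: 4 3-bromo-4,5-dimethoxybenzene-1,2-diol, via aryl formate 3 (not isolated)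
Conditions: 30% aq H2O2, NaOH, THF/H2O, 0 °C to rt, N2; then HCl to pH 3, Na2S2O4 wash
Reagents that add atoms: hydrogen peroxide, OO
Why: Dakin oxidation: hydroperoxide adds to the aldehyde of the ortho-hydroxybenzaldehyde, the electron-rich aryl group migrates to oxygen to give formate 3 and hydroxide hydrolyses it in the flask, while working under nitrogen with a dithionite wash should keep the electron-rich catechol from being oxidised to its quinone.

Step 3
Reactants: 4 3-bromo-4,5-dimethoxybenzene-1,2-diol
Product: 7 4,5-dimethoxy-3-(trimethylsilyl)benzene-1,2-diol, via bis(trimethylsilyl) ether 5 (not isolated), via lithium silylphenoxide 6 (not isolated)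
Conditions: HMDS (1.5 equiv), THF, reflux, then evaporate; n-BuLi (1.1 equiv), THF, −78 °C to rt; aq NH4Cl, rt
Reagents that add atoms: hexamethyldisilazane, C[Si](C)(C)N[Si](C)(C)C
Why: Retro-Brook rearrangement: after O-silylation of both hydroxyls, bromine–lithium exchange at C3 should be followed by a 1,3 shift of the silyl group from the oxygen on C2 to the carbanion, driven by formation of lithium phenoxide 6, and the mildly acidic aqueous quench hydrolyses the remaining labile aryl silyl ether while leaving the C–Si bond intact.

Step 4
Reactants: 7 4,5-dimethoxy-3-(trimethylsilyl)benzene-1,2-diol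
Product: 8 4,5-dimethoxy-3-(trimethylsilyl)-1,2-phenylene bis(trifluoromethanesulfonate)
Conditions: Tf2O (2.4 equiv), pyridine, CH2Cl2, 0 °C to rt, N2
Reagents that add atoms: trifluoromethanesulfonic anhydride, O=S(=O)(C(F)(F)F)OS(=O)(=O)C(F)(F)F
Why: O-Triflation of phenols with Tf2O and pyridine is the usual last step towards ortho-silylaryl triflates, and the aryl–silicon bond should be stable to these fluoride-free conditions.

Step 5
Reactants: 9 2-methoxybenzaldehyde; 10 methyl methoxyacetate
Product: 13 (Z)-2-methoxy-3-(2-methoxyphenyl)acrylic acid, via aldol adduct 11 (not isolated), via methyl ester 12 (not isolated)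
Conditions: NaOMe, MeOH, 0 °C to reflux; then aq NaOH, 60 °C; then HCl to pH 2
Reagents that add atoms: sodium hydroxide, [Na+].[OH-]
Why: Aldol condensation of a non-enolisable aldehyde with the ester enolate (Claisen–Schmidt type), E1cB dehydration of aldol 11 and saponification of ester 12, in which the reversible addition–elimination should favour the Z alkene with the aryl group trans to the carboxyl group, and any E isomer would converge in step 6.

Step 6
Reactants: 8 4,5-dimethoxy-3-(trimethylsilyl)-1,2-phenylene bis(trifluoromethanesulfonate); 13 (Z)-2-methoxy-3-(2-methoxyphenyl)acrylic acid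
Product: 16 racemic trans-3,7,8-trimethoxy-2-(2-methoxyphenyl)-4-oxochroman-5-yl trifluoromethanesulfonate, via aryne 14 (not isolated), via hydroxyaryl enone 15 (not isolated)
Conditions: 8 (1.3 equiv), 13 (1.0 equiv), CsF (4 equiv), THF, 125 °C, sealed tube
Reagents that add atoms: none
Why: Fluoride removes the silyl group from C8a and the triflate on the neighbouring C4a leaves, giving aryne 14; the cesium carboxylate of 13 adds through oxygen to C8a, the carbanion that develops at C4a attacks the new aryl ester carbonyl through a four-membered alkoxide, and its opening gives the ortho-acyl phenoxide 15, a net insertion of the aryne into the carboxyl C–O bond that forms C8a–O1 and C4a–C4. The closest known reaction is the fluoride-induced insertion of arynes into the C–O bond of carboxylic acids, which gives ortho-hydroxyaryl ketones and, with acrylic acids, runs on to chroman-4-ones. Ring C then closes by 6-endo-trig oxa-Michael addition of the C8a phenoxide to C2, the beta carbon of the alpha-methoxy enone, and the enolate is protonated at C3. The C2 and C3 stereocentres are set under thermodynamic control, because the oxa-Michael step and enolisation at C3 are reversible, so the racemic trans isomer with both substituents equatorial should prevail; neither centre survives step 7. The selectivity needed is addition of oxygen to C8a and not to C4a: the strongly electron-withdrawing C5 triflate, expected to outweigh the C8 methoxyl, should polarise the aryne so that negative charge builds at C4a, and its bulk also shields C4a from the carboxylate. Because silicon sits on C8a, only the C4a triflate can be expelled, so the C5 triflate is kept as the masked 5-hydroxyl, and the intramolecular acyl transfer at 125 °C should outrun protonation of the C4a carbanion.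

Step 7
Reactants: 16 racemic trans-3,7,8-trimethoxy-2-(2-methoxyphenyl)-4-oxochroman-5-yl trifluoromethanesulfonate
Product: 17 3,7,8-trimethoxy-2-(2-methoxyphenyl)-4-oxo-4H-chromen-5-yl trifluoromethanesulfonate
Conditions: DDQ (2 equiv), 1,4-dioxane, reflux
Reagents that add atoms: none
Why: Dehydrogenation of a flavanone to the flavone with DDQ, in which hydride is taken from C2 (benzylic and alpha to O1) or from the C3 enol ether and the second hydrogen is lost as a proton, should give the conjugated chromone, erase both stereocentres and leave the triflate and the methyl ethers untouched.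

Step 8
Reactants: 17 3,7,8-trimethoxy-2-(2-methoxyphenyl)-4-oxo-4H-chromen-5-yl trifluoromethanesulfonate
Product: 18 5-hydroxy-3,7,8-trimethoxy-2-(2-methoxyphenyl)-4H-chromen-4-one (5-hydroxy-3,7,8,2'-tetramethoxyflavone)
Conditions: Et4NOH (aq, 2.5 equiv), 1,4-dioxane, rt; then 1 M HCl
Reagents that add atoms: none
Why: Cleavage of an aryl triflate by hydroxide attack at sulfur (S–O scission) with Et4NOH is a known mild deprotection that should be especially easy here because the departing phenoxide is stabilised by the peri carbonyl, while the methyl ethers and the pyranone ring should survive aqueous base at room temperature.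

**Compound list**

1 | 2-hydroxy-4,5-dimethoxybenzaldehyde | O=Cc1cc(OC)c(OC)cc1O | starting material
2 | 3-bromo-2-hydroxy-4,5-dimethoxybenzaldehyde | O=Cc1cc(OC)c(OC)c(Br)c1O | intermediate
3 | 3-bromo-2-hydroxy-4,5-dimethoxyphenyl formate (aryl formate of the Dakin oxidation, formed in the flask) | O=COc1cc(OC)c(OC)c(Br)c1O | intermediate
4 | 3-bromo-4,5-dimethoxybenzene-1,2-diol | Oc1cc(OC)c(OC)c(Br)c1O | intermediate
5 | 3-bromo-4,5-dimethoxy-1,2-bis(trimethylsilyloxy)benzene (formed in the flask) | COc1cc(O[Si](C)(C)C)c(O[Si](C)(C)C)c(Br)c1OC | intermediate
6 | lithium 3,4-dimethoxy-2-(trimethylsilyl)-6-(trimethylsilyloxy)phenolate (formed in the flask after the silyl shift) | [Li+].[O-]c1c([Si](C)(C)C)c(OC)c(OC)cc1O[Si](C)(C)C | intermediate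
7 | 4,5-dimethoxy-3-(trimethylsilyl)benzene-1,2-diol | COc1cc(O)c(O)c([Si](C)(C)C)c1OC | intermediate
8 | 4,5-dimethoxy-3-(trimethylsilyl)-1,2-phenylene bis(trifluoromethanesulfonate) | COc1cc(OS(=O)(=O)C(F)(F)F)c(OS(=O)(=O)C(F)(F)F)c([Si](C)(C)C)c1OC | intermediate
9 | 2-methoxybenzaldehyde | COc1ccccc1C=O | starting material
10 | methyl methoxyacetate | COCC(=O)OC | starting material
11 | methyl 3-hydroxy-2-methoxy-3-(2-methoxyphenyl)propanoate (aldol adduct, mixture of racemic diastereomers, formed in the flask as its sodium alkoxide) | COc1ccccc1C(O)C(OC)C(=O)OC | intermediate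
12 | methyl (Z)-2-methoxy-3-(2-methoxyphenyl)acrylate (formed in the flask) | COc1ccccc1/C=C(\OC)C(=O)OC | intermediate
13 | (Z)-2-methoxy-3-(2-methoxyphenyl)acrylic acid | COc1ccccc1/C=C(\OC)C(=O)O | intermediate
14 | 2,3-didehydro-4,5-dimethoxyphenyl trifluoromethanesulfonate (aryne across C4a–C8a, formed in the flask) | COC1=C(OC)C=C(OS(=O)(=O)C(F)(F)F)C#C1 | intermediate
15 | 3-hydroxy-4,5-dimethoxy-2-[(Z)-2-methoxy-3-(2-methoxyphenyl)acryloyl]phenyl trifluoromethanesulfonate (formed in the flask as its cesium phenoxide) | COc1ccccc1/C=C(\OC)C(=O)c1c(O)c(OC)c(OC)cc1OS(=O)(=O)C(F)(F)F | intermediate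
16 | racemic trans-3,7,8-trimethoxy-2-(2-methoxyphenyl)-4-oxochroman-5-yl trifluoromethanesulfonate, (2S,3S)/(2R,3R) pair, (2S,3S) enantiomer drawn | COc1ccccc1[C@@H]1Oc2c(OC)c(OC)cc(OS(=O)(=O)C(F)(F)F)c2C(=O)[C@H]1OC | intermediate
17 | 3,7,8-trimethoxy-2-(2-methoxyphenyl)-4-oxo-4H-chromen-5-yl trifluoromethanesulfonate | COc1ccccc1-c1oc2c(OC)c(OC)cc(OS(=O)(=O)C(F)(F)F)c2c(=O)c1OC | intermediate
18 | 5-hydroxy-3,7,8-trimethoxy-2-(2-methoxyphenyl)-4H-chromen-4-one (5-hydroxy-3,7,8,2'-tetramethoxyflavone, no stereocentre) | COc1ccccc1-c1oc2c(OC)c(OC)cc(O)c2c(=O)c1OC | target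

**Step count and risks**

Total steps: 8. Longest linear sequence: 7 (steps 1, 2, 3, 4, 6, 7, 8); the acid branch is one step (step 5).

Steps most likely to fail:

1. Step 6 (key step).
   - What may go wrong: the carboxylate may add to both aryne carbons, because the C8 methoxyl polarises the aryne in the sense opposite to the C5 triflate. The C4a carbanion may also be quenched by protonation (aryl ester in place of ketone) or may expel the neighbouring triflate before it reaches the ester carbonyl.
   - Fallback: ring C is built without an aryne on a ring A that lacks the C5 oxygen, and the 5-hydroxyl is introduced last by carbonyl-directed C–H hydroxylation. The fallback sets out from aldehyde 9 and comes back to the route at target 18. Claisen–Schmidt condensation of 9 with commercial 2'-hydroxy-3',4'-dimethoxyacetophenone (KOH, EtOH, rt) should give (E)-1-(2-hydroxy-3,4-dimethoxyphenyl)-3-(2-methoxyphenyl)prop-2-en-1-one F1. Algar–Flynn–Oyamada oxidation (H2O2, NaOH, MeOH, 0 °C to rt), which runs well when the 6' position is unsubstituted, should close ring C to 3-hydroxy-7,8-dimethoxy-2-(2-methoxyphenyl)-4H-chromen-4-one F2. O-Methylation (MeI, K2CO3, acetone, reflux) should give 3,7,8-trimethoxy-2-(2-methoxyphenyl)-4H-chromen-4-one F3. Ruthenium-catalysed hydroxylation of the peri C5–H bond, directed by the C4 carbonyl ([RuCl2(p-cymene)]2, PhI(OCOCF3)2, TFA/TFAA, 80 °C, then aqueous work-up), should then give 18.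

2. Step 7.
   - What may go wrong: hydride abstraction from the electron-poor, triflate-bearing chromanone may be slow, so that DDQ attacks the methoxylated rings or the flavanone reopens to the hydroxyaryl enone on prolonged heating.
   - Fallback: oxidation in two stages through a halide, setting out from 16 and coming back at 17. Alpha-bromination at C3 with phenyltrimethylammonium tribromide (THF, rt), which proceeds through the enol and needs no base, should give 3-bromo-3,7,8-trimethoxy-2-(2-methoxyphenyl)-4-oxochroman-5-yl trifluoromethanesulfonate F4. This alpha-bromo ether should lose HBr across C2–C3 on addition of Et3N to give 17.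

3. Step 3.
   - What may go wrong: n-BuLi may attack the O–Si bonds in competition with bromine–lithium exchange, the silyl shift at the crowded C3 carbanion may be incomplete, or the electron-rich silylcatechol may suffer protodesilylation and air oxidation during the aqueous quench.
   - Fallback: silicon is delivered intermolecularly to a benzyl-protected ring and the catechol is released under neutral conditions, setting out from 4 and coming back at 7. Benzylation (BnBr, K2CO3, DMF, rt) should give 1,2-bis(benzyloxy)-3-bromo-4,5-dimethoxybenzene F5. Bromine–lithium exchange and silylation (n-BuLi, THF, −78 °C; then Me3SiCl) should give [2,3-bis(benzyloxy)-5,6-dimethoxyphenyl]trimethylsilane F6. Hydrogenolysis over palladium on carbon (H2, Pd/C, EtOAc, rt) should give 7 after simple filtration, ready for step 4.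

Further compounds
F1 | step 6 | (E)-1-(2-hydroxy-3,4-dimethoxyphenyl)-3-(2-methoxyphenyl)prop-2-en-1-one | COc1ccccc1/C=C/C(=O)c1ccc(OC)c(OC)c1O
F2 | step 6 | 3-hydroxy-7,8-dimethoxy-2-(2-methoxyphenyl)-4H-chromen-4-one | COc1ccccc1-c1oc2c(OC)c(OC)ccc2c(=O)c1O
F3 | step 6 | 3,7,8-trimethoxy-2-(2-methoxyphenyl)-4H-chromen-4-one | COc1ccccc1-c1oc2c(OC)c(OC)ccc2c(=O)c1OC
F4 | step 7 | 3-bromo-3,7,8-trimethoxy-2-(2-methoxyphenyl)-4-oxochroman-5-yl trifluoromethanesulfonate (racemic, mixture of C3 epimers) | COc1ccccc1C1Oc2c(OC)c(OC)cc(OS(=O)(=O)C(F)(F)F)c2C(=O)C1(Br)OC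
F5 | step 3 | 1,2-bis(benzyloxy)-3-bromo-4,5-dimethoxybenzene | COc1cc(OCc2ccccc2)c(OCc2ccccc2)c(Br)c1OC
F6 | step 3 | [2,3-bis(benzyloxy)-5,6-dimethoxyphenyl]trimethylsilane | COc1cc(OCc2ccccc2)c(OCc2ccccc2)c([Si](C)(C)C)c1OC
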